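**Retrosynthetic overview**

- The route rests on the conjugated bis-enol ether O1–C7a=C3a–C4(OMe)=C5 that spans the dihydrofuran (ring A) and the carbocycle (ring B). C7a/C3a are read as an internal alkyne and C4/C5 as a methoxyalkyne.
- Cutting O1–C7a and C3a–C4 together opens both rings to the acyclic diynol 25, which already holds C2, C3, C6 and C7. Forward, ring A closes first (5-endo-dig) and ring B second (6-endo-dig) in one gold-catalysed cascade.
- 25 is cut at C3–C3a into aryl epoxide 6 (Heck, Shi epoxidation) and diyne 23 (Evans aldol, ozonolysis, Felkin methoxyalkynylation, Ohira–Bestmann). The epoxide opening sets C3 and frees the C2 hydroxyl that starts the cascade.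
- The C7 acyl group travels as a silylated carbinol, since a ketone β,γ to the alkyne would itself cyclise onto it. It is unveiled after the cascade by selective desilylation and oxidation, and buffered fluoride finishes.

Key step: step 17

Remark: benzofuran numbering of the target (O1, C2, C3, C3a, C4 to C7, C7a; C1' is the side-chain carbon on C7) is used for all intermediates. The configuration at C1' is immaterial because it ends as the ketone, and the phenol is carried as a TIPS ether rather than a TBS ether.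

**Route**

Step 1
Reactants: 1 methyl 4-hydroxy-3-iodobenzoate
Product: 2 methyl 3-iodo-4-[(triisopropylsilyl)oxy]benzoate
Conditions: TIPSCl, imidazole, DMF, rt
Reagents that add atoms: chlorotri(propan-2-yl)silane (TIPSCl), CC(C)[Si](Cl)(C(C)C)C(C)C
Why: O-silylation of the phenol; the TIPS ether is chosen because an aryl silyl ether para to an ester must survive Et3N at 80 °C and the pH 10.5 epoxidation medium.

Step 2
Reactants: 2 methyl 3-iodo-4-[(triisopropylsilyl)oxy]benzoate; 3 2-methylbut-3-en-2-ol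
Product: 4 methyl 3-[(E)-3-hydroxy-3-methylbut-1-en-1-yl]-4-[(triisopropylsilyl)oxy]benzoate
Conditions: Pd(OAc)2 (5 mol %), P(o-tol)3, Et3N, MeCN, 80 °C
Reagents that add atoms: none
Why: Mizoroki–Heck reaction through zerovalent palladium; syn-carbopalladation of the terminal alkene and syn-β-hydride elimination give the E-styrene, and the tertiary carbinol cannot isomerise to a ketone.

Step 3
Reactants: 4 methyl 3-[(E)-3-hydroxy-3-methylbut-1-en-1-yl]-4-[(triisopropylsilyl)oxy]benzoate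
Product: 5 methyl 3-[(E)-3-methyl-3-[(triethylsilyl)oxy]but-1-en-1-yl]-4-[(triisopropylsilyl)oxy]benzoate
Conditions: TESOTf, 2,6-lutidine, CH2Cl2, −78 to 0 °C
Reagents that add atoms: triethylsilyl trifluoromethanesulfonate (TESOTf), CC[Si](CC)(CC)OS(=O)(=O)C(F)(F)F
Why: Silylation of the hindered tertiary alcohol with a silyl triflate and a hindered base; capping it here removes any later need to tell it apart from the secondary C2 hydroxyl.

Step 4
Reactants: 5 methyl 3-[(E)-3-methyl-3-[(triethylsilyl)oxy]but-1-en-1-yl]-4-[(triisopropylsilyl)oxy]benzoate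
Product: 6 methyl 3-[(2S,3R)-3-{2-[(triethylsilyl)oxy]propan-2-yl}oxiran-2-yl]-4-[(triisopropylsilyl)oxy]benzoate
Conditions: ent-Shi ketone (the L-fructose-derived enantiomer, 30 mol %), Oxone (2KHSO5·KHSO4·K2SO4), K2CO3, Bu4NHSO4, MeCN–CH2(OMe)2–aq. Na2B4O7 (pH 10.5), 0 °C
Reagents that add atoms: potassium peroxymonosulfate (KHSO5), [K+].OOS(=O)(=O)[O-]
Why: Shi asymmetric epoxidation (chiral dioxirane, spiro transition state) of a trans-disubstituted aryl alkene; the D-fructose-derived ketone gives the (R,R) sense with trans-β-methylstyrene, so its enantiomer delivers oxygen to the opposite face and sets the future C2 (R) and the benzylic carbon (S), the latter to be inverted in step 16.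

Step 5
Reactants: 7 (R)-4-benzyloxazolidin-2-one; 8 (E)-but-2-enoyl chloride
Product: 9 (R)-4-benzyl-3-[(E)-but-2-enoyl]oxazolidin-2-one
Conditions: n-BuLi, THF, −78 °C; then 8, −78 to 0 °C
Reagents that add atoms: none
Why: N-acylation of the lithiated oxazolidinone with an acid chloride.

Step 6
Reactants: 9 (R)-4-benzyl-3-[(E)-but-2-enoyl]oxazolidin-2-one; 10 3-phenylpropanal
Product: 12 (R)-4-benzyl-3-[(2R,3S)-2-ethenyl-3-hydroxy-5-phenylpentanoyl]oxazolidin-2-one, via dibutylboron dienolate 11 (not isolated)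
Conditions: Bu2BOTf, Et3N, CH2Cl2, −78 to 0 °C; 10, −78 to 0 °C; then pH 7 buffer, MeOH, H2O2, 0 °C
Reagents that add atoms: none
Why: Evans syn-aldol reaction in its deconjugative form; γ-enolisation gives the (Z)-boron dienolate 11, which reacts at its α-carbon through a Zimmerman–Traxler chair on the face away from the benzyl group, setting C7 and C1' (2R,3S) and leaving the vinyl group as the latent C6 aldehyde.

Step 7
Reactants: 12 (R)-4-benzyl-3-[(2R,3S)-2-ethenyl-3-hydroxy-5-phenylpentanoyl]oxazolidin-2-one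
Product: 13 (R)-4-benzyl-3-[(2R,3S)-2-ethenyl-5-phenyl-3-[(triethylsilyl)oxy]pentanoyl]oxazolidin-2-one
Conditions: TESCl, imidazole, DMF, 0 °C to rt
Reagents that add atoms: chlorotriethylsilane (TESCl), CC[Si](Cl)(CC)CC
Why: Silylation of the secondary alcohol; the bulky, non-chelating TES ether later makes this arm the large Felkin substituent and is the group removed selectively before the oxidation to the ketone.

Step 8
Reactants: 13 (R)-4-benzyl-3-[(2R,3S)-2-ethenyl-5-phenyl-3-[(triethylsilyl)oxy]pentanoyl]oxazolidin-2-one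
Product: 14 (2S,3S)-2-ethenyl-5-phenyl-3-[(triethylsilyl)oxy]pentan-1-ol
Conditions: LiBH4, MeOH (1 equiv), Et2O, 0 °C
Reagents that add atoms: none
Why: Reductive cleavage of the imide by hydride attack on the exocyclic carbonyl, which frees the primary alcohol whose carbon becomes the alkyne carbon C7a and returns the auxiliary.

Step 9
Reactants: 14 (2S,3S)-2-ethenyl-5-phenyl-3-[(triethylsilyl)oxy]pentan-1-ol
Product: 15 (2S,3S)-2-ethenyl-5-phenyl-3-[(triethylsilyl)oxy]pentyl 2,2-dimethylpropanoate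
Conditions: PivCl, pyridine, DMAP (cat.), CH2Cl2, 0 °C to rt
Reagents that add atoms: 2,2-dimethylpropanoyl chloride (PivCl), CC(C)(C)C(Cl)=O
Why: Acylation of the primary alcohol; the pivalate survives ozone, the alkynide at −78 °C and silylation, and is later removed by hydride without touching silyl ethers or the ynol ether.

Step 10
Reactants: 15 (2S,3S)-2-ethenyl-5-phenyl-3-[(triethylsilyl)oxy]pentyl 2,2-dimethylpropanoate
Product: 16 (2S,3S)-2-formyl-5-phenyl-3-[(triethylsilyl)oxy]pentyl 2,2-dimethylpropanoate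
Conditions: O3, CH2Cl2, −78 °C; then PPh3, −78 °C to rt; used crude
Reagents that add atoms: ozone, [O-][O+]=O
Why: Ozonolysis with reductive work-up cleaves the only alkene to the C6 aldehyde without disturbing C7.

Step 11
Reactants: 16 (2S,3S)-2-formyl-5-phenyl-3-[(triethylsilyl)oxy]pentyl 2,2-dimethylpropanoate; 17 2-chloro-1,1-dimethoxyethane
Product: 19 (2R,3S)-2-[(1R)-1-hydroxy-3-methoxyprop-2-yn-1-yl]-5-phenyl-3-[(triethylsilyl)oxy]pentyl 2,2-dimethylpropanoate, via lithium methoxyacetylide 18 (not isolated)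
Conditions: Et2NH, n-BuLi, THF, 0 °C (LiNEt2, 3 equiv); 17, 0 °C; then 16, −78 °C; aq. NH4Cl at −78 °C
Reagents that add atoms: none
Why: 1,2-Addition of the alkynide 18 (made from 17 by two eliminations and deprotonation) to the α-branched aldehyde; Felkin–Anh attack anti to the bulky CH(OTES) arm, reinforced by 1,3-anti induction from the β-silyloxy group of this 2,3-anti aldehyde, sets C6 (R).

Step 12
Reactants: 19 (2R,3S)-2-[(1R)-1-hydroxy-3-methoxyprop-2-yn-1-yl]-5-phenyl-3-[(triethylsilyl)oxy]pentyl 2,2-dimethylpropanoate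
Product: 20 (2S,3S)-2-[(1R)-1-[(tert-butyldimethylsilyl)oxy]-3-methoxyprop-2-yn-1-yl]-5-phenyl-3-[(triethylsilyl)oxy]pentyl 2,2-dimethylpropanoate
Conditions: TBSCl, imidazole, DMAP (cat.), DMF, rt
Reagents that add atoms: tert-butylchlorodimethylsilane (TBSCl), CC(C)(C)[Si](C)(C)Cl
Why: Silylation of the propargylic alcohol under near-neutral conditions that the acid-labile ynol ether tolerates; TBS is chosen so that the C6 oxygen outlasts the TES groups.

Step 13
Reactants: 20 (2S,3S)-2-[(1R)-1-[(tert-butyldimethylsilyl)oxy]-3-methoxyprop-2-yn-1-yl]-5-phenyl-3-[(triethylsilyl)oxy]pentyl 2,2-dimethylpropanoate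
Product: 21 (2S,3S)-2-[(1R)-1-[(tert-butyldimethylsilyl)oxy]-3-methoxyprop-2-yn-1-yl]-5-phenyl-3-[(triethylsilyl)oxy]pentan-1-ol
Conditions: i-Bu2AlH, CH2Cl2, −78 °C; aq. KNaC4H4O6
Reagents that add atoms: none
Why: Reductive cleavage of the pivalate at −78 °C, where the ynol ether and the silyl ethers are inert to the aluminium hydride.

Step 14
Reactants: 21 (2S,3S)-2-[(1R)-1-[(tert-butyldimethylsilyl)oxy]-3-methoxyprop-2-yn-1-yl]-5-phenyl-3-[(triethylsilyl)oxy]pentan-1-ol
Product: 22 (2S,3S)-2-[(1R)-1-[(tert-butyldimethylsilyl)oxy]-3-methoxyprop-2-yn-1-yl]-5-phenyl-3-[(triethylsilyl)oxy]pentanal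
Conditions: Dess–Martin periodinane, NaHCO3, CH2Cl2, 0 °C to rt
Reagents that add atoms: none
Why: Dess–Martin oxidation of the primary alcohol with NaHCO3 buffering, which keeps the medium non-acidic for the ynol ether and does not epimerise C7.

Step 15
Reactants: 22 (2S,3S)-2-[(1R)-1-[(tert-butyldimethylsilyl)oxy]-3-methoxyprop-2-yn-1-yl]-5-phenyl-3-[(triethylsilyl)oxy]pentanal
Product: 23 (3S,4R)-4-[(tert-butyldimethylsilyl)oxy]-6-methoxy-3-[(1S)-3-phenyl-1-[(triethylsilyl)oxy]propyl]hexa-1,5-diyne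
Conditions: dimethyl (1-diazo-2-oxopropyl)phosphonate, K2CO3, MeOH, 0 °C to rt
Reagents that add atoms: dimethyl (1-diazo-2-oxopropyl)phosphonate (Ohira–Bestmann reagent), COP(=O)(OC)C(=[N+]=[N-])C(C)=O
Why: Ohira–Bestmann (Seyferth–Gilbert) homologation; the diazomethylphosphonate anion adds to the aldehyde and the alkylidene carbene rearranges to the terminal alkyne, the cold carbonate–methanol medium being mild enough for the α-stereocentre and the β-silyloxy groups.

Step 16
Reactants: 23 (3S,4R)-4-[(tert-butyldimethylsilyl)oxy]-6-methoxy-3-[(1S)-3-phenyl-1-[(triethylsilyl)oxy]propyl]hexa-1,5-diyne; 6 methyl 3-[(2S,3R)-3-{2-[(triethylsilyl)oxy]propan-2-yl}oxiran-2-yl]-4-[(triisopropylsilyl)oxy]benzoate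
Product: 25 methyl 3-[(3R,4S,7R,8R)-3-[(tert-butyldimethylsilyl)oxy]-8-hydroxy-1-methoxy-9-methyl-4-[(1S)-3-phenyl-1-[(triethylsilyl)oxy]propyl]-9-[(triethylsilyl)oxy]deca-1,5-diyn-7-yl]-4-[(triisopropylsilyl)oxy]benzoate, via lithium alkynide 24 (not isolated)
Conditions: 23 (1.5 equiv), n-BuLi, THF, −78 °C; BF3·OEt2, −78 °C; then 6, −78 °C
Reagents that add atoms: none
Why: Yamaguchi–Hirao epoxide opening; the alkynide 24 activated by BF3 attacks the benzylic oxirane carbon from the back (the other oxirane carbon is neopentyl-like), so C3 is set (R) by inversion, C2 keeps its configuration, and its oxygen emerges as the only free hydroxyl.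

Step 17
Reactants: 25 methyl 3-[(3R,4S,7R,8R)-3-[(tert-butyldimethylsilyl)oxy]-8-hydroxy-1-methoxy-9-methyl-4-[(1S)-3-phenyl-1-[(triethylsilyl)oxy]propyl]-9-[(triethylsilyl)oxy]deca-1,5-diyn-7-yl]-4-[(triisopropylsilyl)oxy]benzoate
Product: 27 methyl 3-[(2R,3S,6S,7S)-6-[(tert-butyldimethylsilyl)oxy]-4-methoxy-7-[(1S)-3-phenyl-1-[(triethylsilyl)oxy]propyl]-2-{2-[(triethylsilyl)oxy]propan-2-yl}-2,3,6,7-tetrahydro-1-benzofuran-3-yl]-4-[(triisopropylsilyl)oxy]benzoate, via 2,3-dihydrofuran 26 (not isolated)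
Conditions: Ph3PAuNTf2 (5 mol %), 4 Å molecular sieves, CH2Cl2, 0 °C to rt
Reagents that add atoms: none
Why: Proposed new method: π-coordination of cationic monovalent gold to the C3a≡C7a alkyne lets the only free hydroxyl (on C2) add across it in a 5-endo-dig closure (ring A, bond O1–C7a), and protodeauration releases the 2,3-dihydrofuran 26, an enol ether whose β-carbon C3a is the most nucleophilic carbon in the molecule. Gold then activates the methoxyalkyne, which is polarised like a ketene oxonium ion (gold on C5, positive charge on the methoxy-bearing C4), so C3a attacks C4 in a 6-endo-dig closure (ring B, bond C3a–C4); loss of the C3a proton from the oxocarbenium ion and protodeauration at C5 give the conjugated bis-enol ether 27. The closest known reaction types are the gold-catalysed 5-endo-dig cycloisomerisation of homopropargylic alcohols to 2,3-dihydrofurans and gold-catalysed carbocyclisations in which enol ethers attack alkynes or π-nucleophiles attack gold-activated ynol ethers and ynamides at the heteroatom-bearing carbon; their union in one cascade on a diynol is without precedent. No stereocentre is formed: C2, C3, C6 and C7 come unchanged from 25, and none of them becomes sp2. The step needs chemoselectivity (the secondary C2 hydroxyl rather than the tertiary one, which would close 5-exo onto C3a; a C–C bond to C4 rather than a 5-exo closure onto C5), and this is secured by the triethylsilyl cap on the tertiary oxygen and by the innate polarisation of the ynol ether. The neutral, dry medium is chosen so that the ynol ether is not hydrated and the allylic C6 silyloxy group next to the C7 hydrogen is not lost with aromatisation.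

Step 18
Reactants: 27 methyl 3-[(2R,3S,6S,7S)-6-[(tert-butyldimethylsilyl)oxy]-4-methoxy-7-[(1S)-3-phenyl-1-[(triethylsilyl)oxy]propyl]-2-{2-[(triethylsilyl)oxy]propan-2-yl}-2,3,6,7-tetrahydro-1-benzofuran-3-yl]-4-[(triisopropylsilyl)oxy]benzoate
Product: 28 methyl 3-[(2R,3S,6S,7S)-6-[(tert-butyldimethylsilyl)oxy]-7-[(1S)-1-hydroxy-3-phenylpropyl]-2-(2-hydroxypropan-2-yl)-4-methoxy-2,3,6,7-tetrahydro-1-benzofuran-3-yl]-4-[(triisopropylsilyl)oxy]benzoate
Conditions: HF·pyridine, pyridine, THF, 0 °C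
Reagents that add atoms: none
Why: Acidic fluoride cleaves TES ethers well before TBS ethers and spares aryl silyl ethers, so pyridine-buffered HF·pyridine should remove both TES groups and expose the C1' carbinol while the C6 TBS ether and the phenol TIPS ether stay in place.

Step 19
Reactants: 28 methyl 3-[(2R,3S,6S,7S)-6-[(tert-butyldimethylsilyl)oxy]-7-[(1S)-1-hydroxy-3-phenylpropyl]-2-(2-hydroxypropan-2-yl)-4-methoxy-2,3,6,7-tetrahydro-1-benzofuran-3-yl]-4-[(triisopropylsilyl)oxy]benzoate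
Product: 29 methyl 3-[(2R,3S,6S,7S)-6-[(tert-butyldimethylsilyl)oxy]-2-(2-hydroxypropan-2-yl)-4-methoxy-7-(3-phenylpropanoyl)-2,3,6,7-tetrahydro-1-benzofuran-3-yl]-4-[(triisopropylsilyl)oxy]benzoate
Conditions: Dess–Martin periodinane, NaHCO3, CH2Cl2, 0 °C
Reagents that add atoms: none
Why: Dess–Martin oxidation of the only secondary alcohol to the ketone (the tertiary alcohol is inert), with NaHCO3 buffering so that the now enolisable C7 and the bis-enol ether meet neither acid nor base.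

Step 20
Reactants: 29 methyl 3-[(2R,3S,6S,7S)-6-[(tert-butyldimethylsilyl)oxy]-2-(2-hydroxypropan-2-yl)-4-methoxy-7-(3-phenylpropanoyl)-2,3,6,7-tetrahydro-1-benzofuran-3-yl]-4-[(triisopropylsilyl)oxy]benzoate
Product: 30 methyl 4-hydroxy-3-[(2R,3S,6S,7S)-6-hydroxy-2-(2-hydroxypropan-2-yl)-4-methoxy-7-(3-phenylpropanoyl)-2,3,6,7-tetrahydro-1-benzofuran-3-yl]benzoate (CNP0080427.1)
Conditions: Bu4NF, AcOH (1:1), THF, 0 °C to rt
Reagents that add atoms: none
Why: Fluoride-mediated desilylation buffered with acetic acid removes the aryl TIPS and the C6 TBS ethers without the basicity that would cause E1cB loss of the C6 oxygen from the β-silyloxy ketone and aromatisation.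

**Compound list**

1 | methyl 4-hydroxy-3-iodobenzoate | COC(=O)c1ccc(O)c(I)c1 | starting material
2 | methyl 3-iodo-4-[(triisopropylsilyl)oxy]benzoate | COC(=O)c1ccc(O[Si](C(C)C)(C(C)C)C(C)C)c(I)c1 | intermediate
3 | 2-methylbut-3-en-2-ol | CC(C)(O)C=C | starting material
4 | methyl 3-[(E)-3-hydroxy-3-methylbut-1-en-1-yl]-4-[(triisopropylsilyl)oxy]benzoate | COC(=O)c1ccc(O[Si](C(C)C)(C(C)C)C(C)C)c(/C=C/C(C)(C)O)c1 | intermediate
5 | methyl 3-[(E)-3-methyl-3-[(triethylsilyl)oxy]but-1-en-1-yl]-4-[(triisopropylsilyl)oxy]benzoate | COC(=O)c1ccc(O[Si](C(C)C)(C(C)C)C(C)C)c(/C=C/C(C)(C)O[Si](CC)(CC)CC)c1 | intermediate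
6 | methyl 3-[(2S,3R)-3-{2-[(triethylsilyl)oxy]propan-2-yl}oxiran-2-yl]-4-[(triisopropylsilyl)oxy]benzoate | COC(=O)c1ccc(O[Si](C(C)C)(C(C)C)C(C)C)c([C@@H]2O[C@H]2C(C)(C)O[Si](CC)(CC)CC)c1 | intermediate
7 | (R)-4-benzyloxazolidin-2-one | O=C1N[C@H](Cc2ccccc2)CO1 | starting material
8 | (E)-but-2-enoyl chloride | C/C=C/C(Cl)=O | starting material
9 | (R)-4-benzyl-3-[(E)-but-2-enoyl]oxazolidin-2-one | C/C=C/C(=O)N1[C@H](Cc2ccccc2)COC1=O | intermediate
10 | 3-phenylpropanal | O=CCCc1ccccc1 | starting material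
11 | dibutylboron (Z)-dienolate of 9 | C=C/C=C(\OB(CCCC)CCCC)N1[C@H](Cc2ccccc2)COC1=O | intermediate
12 | (R)-4-benzyl-3-[(2R,3S)-2-ethenyl-3-hydroxy-5-phenylpentanoyl]oxazolidin-2-one | C=C[C@H]([C@@H](O)CCc1ccccc1)C(=O)N1[C@H](Cc2ccccc2)COC1=O | intermediate
13 | (R)-4-benzyl-3-[(2R,3S)-2-ethenyl-5-phenyl-3-[(triethylsilyl)oxy]pentanoyl]oxazolidin-2-one | C=C[C@H]([C@@H](O[Si](CC)(CC)CC)CCc1ccccc1)C(=O)N1[C@H](Cc2ccccc2)COC1=O | intermediate
14 | (2S,3S)-2-ethenyl-5-phenyl-3-[(triethylsilyl)oxy]pentan-1-ol | C=C[C@H]([C@@H](O[Si](CC)(CC)CC)CCc1ccccc1)CO | intermediate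
15 | (2S,3S)-2-ethenyl-5-phenyl-3-[(triethylsilyl)oxy]pentyl 2,2-dimethylpropanoate | C=C[C@H]([C@@H](O[Si](CC)(CC)CC)CCc1ccccc1)COC(=O)C(C)(C)C | intermediate
16 | (2S,3S)-2-formyl-5-phenyl-3-[(triethylsilyl)oxy]pentyl 2,2-dimethylpropanoate | O=C[C@H]([C@@H](O[Si](CC)(CC)CC)CCc1ccccc1)COC(=O)C(C)(C)C | intermediate
17 | 2-chloro-1,1-dimethoxyethane | COC(CCl)OC | starting material
18 | lithium methoxyacetylide | COC#C[Li] | intermediate
19 | (2R,3S)-2-[(1R)-1-hydroxy-3-methoxyprop-2-yn-1-yl]-5-phenyl-3-[(triethylsilyl)oxy]pentyl 2,2-dimethylpropanoate | COC#C[C@H](O)[C@H]([C@@H](O[Si](CC)(CC)CC)CCc1ccccc1)COC(=O)C(C)(C)C | intermediate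
20 | (2S,3S)-2-[(1R)-1-[(tert-butyldimethylsilyl)oxy]-3-methoxyprop-2-yn-1-yl]-5-phenyl-3-[(triethylsilyl)oxy]pentyl 2,2-dimethylpropanoate | COC#C[C@H](O[Si](C)(C)C(C)(C)C)[C@H]([C@@H](O[Si](CC)(CC)CC)CCc1ccccc1)COC(=O)C(C)(C)C | intermediate
21 | (2S,3S)-2-[(1R)-1-[(tert-butyldimethylsilyl)oxy]-3-methoxyprop-2-yn-1-yl]-5-phenyl-3-[(triethylsilyl)oxy]pentan-1-ol | COC#C[C@H](O[Si](C)(C)C(C)(C)C)[C@H]([C@@H](O[Si](CC)(CC)CC)CCc1ccccc1)CO | intermediate
22 | (2S,3S)-2-[(1R)-1-[(tert-butyldimethylsilyl)oxy]-3-methoxyprop-2-yn-1-yl]-5-phenyl-3-[(triethylsilyl)oxy]pentanal | COC#C[C@H](O[Si](C)(C)C(C)(C)C)[C@H]([C@@H](O[Si](CC)(CC)CC)CCc1ccccc1)C=O | intermediate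
23 | (3S,4R)-4-[(tert-butyldimethylsilyl)oxy]-6-methoxy-3-[(1S)-3-phenyl-1-[(triethylsilyl)oxy]propyl]hexa-1,5-diyne | COC#C[C@H](O[Si](C)(C)C(C)(C)C)[C@H]([C@@H](O[Si](CC)(CC)CC)CCc1ccccc1)C#C | intermediate
24 | lithium alkynide of 23 (lithium on the terminal alkyne carbon) | COC#C[C@H](O[Si](C)(C)C(C)(C)C)[C@H]([C@@H](O[Si](CC)(CC)CC)CCc1ccccc1)C#C[Li] | intermediate
25 | methyl 3-[(3R,4S,7R,8R)-3-[(tert-butyldimethylsilyl)oxy]-8-hydroxy-1-methoxy-9-methyl-4-[(1S)-3-phenyl-1-[(triethylsilyl)oxy]propyl]-9-[(triethylsilyl)oxy]deca-1,5-diyn-7-yl]-4-[(triisopropylsilyl)oxy]benzoate (acyclic diynol, precursor of the key step) | COC(=O)c1ccc(O[Si](C(C)C)(C(C)C)C(C)C)c([C@H]([C@@H](O)C(C)(C)O[Si](CC)(CC)CC)C#C[C@@H]([C@H](CCc2ccccc2)O[Si](CC)(CC)CC)[C@@H](O[Si](C)(C)C(C)(C)C)C#COC)c1 | intermediate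
26 | methyl 3-[(2R,3R)-5-[(1S,2R)-2-[(tert-butyldimethylsilyl)oxy]-4-methoxy-1-[(1S)-3-phenyl-1-[(triethylsilyl)oxy]propyl]but-3-yn-1-yl]-2-{2-[(triethylsilyl)oxy]propan-2-yl}-2,3-dihydrofuran-3-yl]-4-[(triisopropylsilyl)oxy]benzoate (ring A closed, methoxyalkyne intact) | COC(=O)c1ccc(O[Si](C(C)C)(C(C)C)C(C)C)c([C@H]2C=C(O[C@H]2C(C)(C)O[Si](CC)(CC)CC)[C@@H]([C@H](CCc3ccccc3)O[Si](CC)(CC)CC)[C@@H](O[Si](C)(C)C(C)(C)C)C#COC)c1 | intermediate
27 | methyl 3-[(2R,3S,6S,7S)-6-[(tert-butyldimethylsilyl)oxy]-4-methoxy-7-[(1S)-3-phenyl-1-[(triethylsilyl)oxy]propyl]-2-{2-[(triethylsilyl)oxy]propan-2-yl}-2,3,6,7-tetrahydro-1-benzofuran-3-yl]-4-[(triisopropylsilyl)oxy]benzoate (product of the key step) | COC(=O)c1ccc(O[Si](C(C)C)(C(C)C)C(C)C)c([C@H]2C3=C(O[C@H]2C(C)(C)O[Si](CC)(CC)CC)[C@@H]([C@H](CCc4ccccc4)O[Si](CC)(CC)CC)[C@@H](O[Si](C)(C)C(C)(C)C)C=C3OC)c1 | intermediate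
28 | methyl 3-[(2R,3S,6S,7S)-6-[(tert-butyldimethylsilyl)oxy]-7-[(1S)-1-hydroxy-3-phenylpropyl]-2-(2-hydroxypropan-2-yl)-4-methoxy-2,3,6,7-tetrahydro-1-benzofuran-3-yl]-4-[(triisopropylsilyl)oxy]benzoate | COC(=O)c1ccc(O[Si](C(C)C)(C(C)C)C(C)C)c([C@H]2C3=C(O[C@H]2C(C)(C)O)[C@@H]([C@H](CCc4ccccc4)O)[C@@H](O[Si](C)(C)C(C)(C)C)C=C3OC)c1 | intermediate
29 | methyl 3-[(2R,3S,6S,7S)-6-[(tert-butyldimethylsilyl)oxy]-2-(2-hydroxypropan-2-yl)-4-methoxy-7-(3-phenylpropanoyl)-2,3,6,7-tetrahydro-1-benzofuran-3-yl]-4-[(triisopropylsilyl)oxy]benzoate | COC(=O)c1ccc(O[Si](C(C)C)(C(C)C)C(C)C)c([C@H]2C3=C(O[C@H]2C(C)(C)O)[C@@H](C(=O)CCc4ccccc4)[C@@H](O[Si](C)(C)C(C)(C)C)C=C3OC)c1 | intermediate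
30 | methyl 4-hydroxy-3-[(2R,3S,6S,7S)-6-hydroxy-2-(2-hydroxypropan-2-yl)-4-methoxy-7-(3-phenylpropanoyl)-2,3,6,7-tetrahydro-1-benzofuran-3-yl]benzoate (CNP0080427.1) | COC(=O)c1ccc(O)c([C@H]2C3=C(O[C@H]2C(C)(C)O)[C@@H](C(=O)CCc4ccccc4)[C@@H](O)C=C3OC)c1 | target

**Step count**

Total: 20 steps. Longest linear sequence: 16 steps (steps 5 to 20); the epoxide branch (steps 1 to 4) joins at step 16.

**Steps most likely to fail**

1. Step 17 (gold cascade, the one step beyond known chemistry). The cascade may halt after ring A, with protodeauration to 26 and no engagement of the ynol ether. The gold-bound ynol ether may be hydrated by traces of water or closed 5-exo at C5. The allylic C6 silyloxy group may ionise and the ring aromatise. The fallback uses only known reaction types, sets out from aldehyde 16 and comes back at 27. CH2=CHMgBr adds to 16 (THF, −78 °C, same Felkin sense) to give the allylic alcohol F1. TBSCl and imidazole give the silyl ether F2, i-Bu2AlH frees the primary alcohol F3, Dess–Martin oxidation gives the aldehyde F4, and Ohira–Bestmann homologation gives the enyne F5. Its lithium alkynide with BF3·OEt2 opens epoxide 6 as in step 16 to give the homopropargylic alcohol F6. Iodine and NaHCO3 in MeCN then close ring A by 5-endo-dig iodoetherification to the 3-iodo-4,5-dihydrofuran F7. Stille coupling with tributyl(1-methoxyvinyl)stannane (Pd(PPh3)4, CuI, DMF) brings in C4 with its methoxy group as the 2-methoxydiene F8. Ring-closing metathesis with the second-generation Grubbs catalyst joins C4 to C5 with loss of ethene and gives 27.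

2. Step 16 (epoxide opening). BF3 may ionise the benzylic C–O bond before the alkynide arrives, which would erode the inversion at C3 or lead to a hydride shift. The branched alkynide may attack the hindered oxirane too slowly. BF3 may also attack the ynol ether or promote alkynylation of the benzoate. The fallback sets out from allylic alcohol 4 (with alkyne 23) and comes back at 28. Shi epoxidation of the free alcohol 4 with the same ketone gives the epoxy alcohol F9. Its lithium alkoxide is treated with the diethylaluminium alkynide made from 24 and Et2AlCl (toluene, 0 °C). The aluminium is held on the tertiary oxygen and the alkynyl group is delivered to the distal, benzylic carbon with inversion and without BF3, giving the diol F10. N-(Trimethylsilyl)imidazole gives the bis(trimethylsilyl) ether F11. K2CO3 in MeOH at 0 °C removes the less hindered secondary silyl group and leaves the tertiary trimethylsilyl ether F12. The gold cascade of step 17 then gives the tetrahydrobenzofuran F13. The HF·pyridine treatment of step 18 removes the trimethylsilyl group together with the triethylsilyl group and returns the material at 28.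

3. Step 11 (methoxyalkynylation). Facial selectivity of the alkynide addition may be insufficient, or the pivalate may migrate to the new alkoxide if the quench is not cold. The fallback sets out from the product mixture of step 11 and comes back at 19. Activated MnO2 in CH2Cl2 oxidises the mixture of 19 and its C6 epimer F14 to the single ynone F15. Transfer hydrogenation with RuCl[(R,R)-TsDPEN](p-cymene) in i-PrOH is a reagent-controlled reduction, for which the (S,S) catalyst is known to give (S)-propargylic alcohols from alkynyl ketones. It should return the (R)-carbinol 19.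

**Further compounds**

F1 | step 17 | (2R,3S)-2-[(1S)-1-hydroxyprop-2-en-1-yl]-5-phenyl-3-[(triethylsilyl)oxy]pentyl 2,2-dimethylpropanoate | C=C[C@H](O)[C@H]([C@@H](O[Si](CC)(CC)CC)CCc1ccccc1)COC(=O)C(C)(C)C
F2 | step 17 | (2S,3S)-2-[(1S)-1-[(tert-butyldimethylsilyl)oxy]prop-2-en-1-yl]-5-phenyl-3-[(triethylsilyl)oxy]pentyl 2,2-dimethylpropanoate | C=C[C@H](O[Si](C)(C)C(C)(C)C)[C@H]([C@@H](O[Si](CC)(CC)CC)CCc1ccccc1)COC(=O)C(C)(C)C
F3 | step 17 | (2S,3S)-2-[(1S)-1-[(tert-butyldimethylsilyl)oxy]prop-2-en-1-yl]-5-phenyl-3-[(triethylsilyl)oxy]pentan-1-ol | C=C[C@H](O[Si](C)(C)C(C)(C)C)[C@H]([C@@H](O[Si](CC)(CC)CC)CCc1ccccc1)CO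
F4 | step 17 | (2S,3S)-2-[(1S)-1-[(tert-butyldimethylsilyl)oxy]prop-2-en-1-yl]-5-phenyl-3-[(triethylsilyl)oxy]pentanal | C=C[C@H](O[Si](C)(C)C(C)(C)C)[C@H]([C@@H](O[Si](CC)(CC)CC)CCc1ccccc1)C=O
F5 | step 17 | (3S,4S)-4-[(tert-butyldimethylsilyl)oxy]-3-[(1S)-3-phenyl-1-[(triethylsilyl)oxy]propyl]hex-5-en-1-yne | C=C[C@H](O[Si](C)(C)C(C)(C)C)[C@H]([C@@H](O[Si](CC)(CC)CC)CCc1ccccc1)C#C
F6 | step 17 | analogue of 25 with a vinyl group on C6 in place of the methoxyalkyne (homopropargylic alcohol) | COC(=O)c1ccc(O[Si](C(C)C)(C(C)C)C(C)C)c([C@H]([C@@H](O)C(C)(C)O[Si](CC)(CC)CC)C#C[C@@H]([C@H](CCc2ccccc2)O[Si](CC)(CC)CC)[C@@H](O[Si](C)(C)C(C)(C)C)C=C)c1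
F7 | step 17 | 3-iodo-4,5-dihydrofuran from F6 (iodine on C3a, ring A closed) | COC(=O)c1ccc(O[Si](C(C)C)(C(C)C)C(C)C)c([C@H]2C(I)=C(O[C@H]2C(C)(C)O[Si](CC)(CC)CC)[C@@H]([C@H](CCc3ccccc3)O[Si](CC)(CC)CC)[C@@H](O[Si](C)(C)C(C)(C)C)C=C)c1
F8 | step 17 | 2-methoxydiene from F7 (1-methoxyvinyl group on C3a) | COC(=O)c1ccc(O[Si](C(C)C)(C(C)C)C(C)C)c([C@H]2C(C(=C)OC)=C(O[C@H]2C(C)(C)O[Si](CC)(CC)CC)[C@@H]([C@H](CCc3ccccc3)O[Si](CC)(CC)CC)[C@@H](O[Si](C)(C)C(C)(C)C)C=C)c1
F9 | step 16 | methyl 3-[(2S,3R)-3-(2-hydroxypropan-2-yl)oxiran-2-yl]-4-[(triisopropylsilyl)oxy]benzoate | COC(=O)c1ccc(O[Si](C(C)C)(C(C)C)C(C)C)c([C@@H]2O[C@H]2C(C)(C)O)c1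
F10 | step 16 | analogue of 25 with the tertiary hydroxyl free (C2, tertiary diol) | COC(=O)c1ccc(O[Si](C(C)C)(C(C)C)C(C)C)c([C@H]([C@@H](O)C(C)(C)O)C#C[C@@H]([C@H](CCc2ccccc2)O[Si](CC)(CC)CC)[C@@H](O[Si](C)(C)C(C)(C)C)C#COC)c1
F11 | step 16 | bis(trimethylsilyl) ether of F10 | COC(=O)c1ccc(O[Si](C(C)C)(C(C)C)C(C)C)c([C@H]([C@@H](O[Si](C)(C)C)C(C)(C)O[Si](C)(C)C)C#C[C@@H]([C@H](CCc2ccccc2)O[Si](CC)(CC)CC)[C@@H](O[Si](C)(C)C(C)(C)C)C#COC)c1
F12 | step 16 | analogue of 25 with a trimethylsilyl ether on the tertiary oxygen and the C2 hydroxyl free | COC(=O)c1ccc(O[Si](C(C)C)(C(C)C)C(C)C)c([C@H]([C@@H](O)C(C)(C)O[Si](C)(C)C)C#C[C@@H]([C@H](CCc2ccccc2)O[Si](CC)(CC)CC)[C@@H](O[Si](C)(C)C(C)(C)C)C#COC)c1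
F13 | step 16 | analogue of 27 with a trimethylsilyl ether on the tertiary oxygen | COC(=O)c1ccc(O[Si](C(C)C)(C(C)C)C(C)C)c([C@H]2C3=C(O[C@H]2C(C)(C)O[Si](C)(C)C)[C@@H]([C@H](CCc4ccccc4)O[Si](CC)(CC)CC)[C@@H](O[Si](C)(C)C(C)(C)C)C=C3OC)c1
F14 | step 11 | C6 epimer of 19, (2R,3S)-2-[(1S)-1-hydroxy-3-methoxyprop-2-yn-1-yl]-5-phenyl-3-[(triethylsilyl)oxy]pentyl 2,2-dimethylpropanoate | COC#C[C@@H](O)[C@H]([C@@H](O[Si](CC)(CC)CC)CCc1ccccc1)COC(=O)C(C)(C)C
F15 | step 11 | (2S,3S)-2-(3-methoxyprop-2-ynoyl)-5-phenyl-3-[(triethylsilyl)oxy]pentyl 2,2-dimethylpropanoate | COC#CC(=O)[C@H]([C@@H](O[Si](CC)(CC)CC)CCc1ccccc1)COC(=O)C(C)(C)C
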